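**Retrosynthetic overview**
- Feature: the C4 methyl carbinol with C5, C6 and the chain C3–C2–C1 is the carbon skeleton of (R)-linalool (carbinol carbon, vinyl group, three-carbon chain), and ring B (C5–C10) is a cyclohexene retron once a C6=C7 alkene is written.
- Endgame: phenol methyl ethers and both formyl groups off (aryl bromination, lithiation, DMF); C1'–aryl bond by Friedel–Crafts allylation of 1,3,5-trimethoxybenzene with a C1'–C3' dimethylallyl cation; C1–C1' from an axial C1 aldehyde, whose C1 centre comes from C4-hydroxyl-directed hydrogenation of a C1 enoate made from the C1 ketone.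
- Key disconnection: intramolecular Diels–Alder reaction forming C5–C10 and C8–C9. It closes ring B (cycloadduct) and ring A (tether C1–C4) in one step and sets C5, C9 and C10. The C9 ester is then removed by reduction, oxidation and decarbonylation.
- Triene: C1 aldehyde from ozonolysis of silylated (R)-linalool; C9/C10 from an (E)-β-triflyloxy enoate (Nozaki–Hiyama–Kishi coupling); C7/C8/C11 from the enol triflate of 3-hydroxy-3-methylbutan-2-one (Heck coupling).
- Ring order: rings A and B together in step 11; the aromatic ring is brought in intact.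

Key step: step 11

Remark: locants follow eudesmane numbering (C1' is the benzylic carbon; β is the face of the C10 methyl); commercial (R)-linalool is assumed enantiomerically pure. The C1 carbinol is set deliberately (steps 5 and 6), because in the chair tether its configuration either supports or opposes the preference of the C4 centre.

**Step 1**
Reactants: 1 (R)-(−)-linalool
Product: 2 (3R)-3,7-dimethyl-3-(triethylsilyloxy)octa-1,6-diene
Conditions: Et3SiOTf, 2,6-lutidine, CH2Cl2, 0 °C
Reagents that add atoms: triethylsilyl triflate CC[Si](CC)(CC)OS(=O)(=O)C(F)(F)F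
Why: Silyl ether formation on the tertiary alcohol with the reactive silyl triflate; the stereocentre is not touched.

**Step 2**
Reactants: 2 (3R)-3,7-dimethyl-3-(triethylsilyloxy)octa-1,6-diene
Product: 4 (4R)-4-methyl-4-(triethylsilyloxy)hex-5-enal, via secondary ozonide 3 (not isolated)
Conditions: O3 (1 equiv, Sudan Red 7B end point), CH2Cl2, −78 °C; Me2S, −78 °C → rt
Reagents that add atoms: ozone [O-][O+]=O
Why: Ozonolysis with reductive work-up; the electron-rich trisubstituted alkene reacts much faster than the hindered monosubstituted vinyl group, so one equivalent should cleave only the former.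

**Step 3**
Reactants: 5 methyl acetoacetate
Product: 6 methyl (2E)-3-(trifluoromethanesulfonyloxy)but-2-enoate
Conditions: Tf2O, aq. Me4NOH, hexanes, 5 °C
Reagents that add atoms: triflic anhydride FC(F)(F)S(=O)(=O)OS(=O)(=O)C(F)(F)F
Why: O-triflation of the β-keto ester enolate under biphasic conditions; the non-chelating tetramethylammonium enolate reacts in its extended form and should give the E enol triflate (triflate trans to the ester).

**Step 4**
Reactants: 4 (4R)-4-methyl-4-(triethylsilyloxy)hex-5-enal; 6 methyl (2E)-3-(trifluoromethanesulfonyloxy)but-2-enoate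
Product: 7 methyl (2E,4RS,7R)-4-hydroxy-3,7-dimethyl-7-(triethylsilyloxy)nona-2,8-dienoate
Conditions: CrCl2 (4 equiv), NiCl2 (2 mol %), DMF, rt
Reagents that add atoms: none
Why: Nozaki–Hiyama–Kishi coupling: zerovalent nickel inserts into the alkenyl triflate, transmetalation gives an alkenyl species of trivalent chromium that adds only to the aldehyde with retention of alkene geometry; the new carbinol centre is not controlled and is erased in step 5.

**Step 5**
Reactants: 7 methyl (2E,4RS,7R)-4-hydroxy-3,7-dimethyl-7-(triethylsilyloxy)nona-2,8-dienoate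
Product: 8 methyl (2E,7R)-3,7-dimethyl-4-oxo-7-(triethylsilyloxy)nona-2,8-dienoate
Conditions: Dess–Martin periodinane, NaHCO3, CH2Cl2, 0 °C → rt
Reagents that add atoms: none
Why: Dess–Martin oxidation of the secondary allylic alcohol under buffered conditions that spare the silyl ether and the E enoate.

**Step 6**
Reactants: 8 methyl (2E,7R)-3,7-dimethyl-4-oxo-7-(triethylsilyloxy)nona-2,8-dienoate
Product: 9 methyl (2E,4S,7R)-4-hydroxy-3,7-dimethyl-7-(triethylsilyloxy)nona-2,8-dienoate
Conditions: (R)-2-methyl-CBS-oxazaborolidine (0.3 equiv), catecholborane, toluene, −78 °C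
Reagents that add atoms: none
Why: Corey–Bakshi–Shibata reduction; the α-branched alkenyl group is the large substituent, so the (R)-catalyst should deliver hydride to give the (4S) carbinol (C1) under reagent control, and catecholborane at low temperature spares the vinyl group and the enoate.

**Step 7**
Reactants: 10 3-hydroxy-3-methylbutan-2-one
Product: 11 3-methyl-3-(triethylsilyloxy)butan-2-one
Conditions: Et3SiOTf, 2,6-lutidine, CH2Cl2, 0 °C
Reagents that add atoms: triethylsilyl triflate CC[Si](CC)(CC)OS(=O)(=O)C(F)(F)F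
Why: Silyl ether formation on the tertiary α-hydroxy ketone.

**Step 8**
Reactants: 11 3-methyl-3-(triethylsilyloxy)butan-2-one
Product: 12 3-methyl-3-(triethylsilyloxy)but-1-en-2-yl trifluoromethanesulfonate
Conditions: KN(SiMe3)2, THF, −78 °C; PhNTf2, −78 → 0 °C
Reagents that add atoms: N-phenylbis(trifluoromethanesulfonimide) FC(F)(F)S(=O)(=O)N(c1ccccc1)S(=O)(=O)C(F)(F)F
Why: The ketone can enolise only toward the methyl group, and O-triflation of the potassium enolate gives the enol triflate.

**Step 9**
Reactants: 9 methyl (2E,4S,7R)-4-hydroxy-3,7-dimethyl-7-(triethylsilyloxy)nona-2,8-dienoate; 12 3-methyl-3-(triethylsilyloxy)but-1-en-2-yl trifluoromethanesulfonate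
Product: 13 methyl (2E,4S,7R,8E)-4-hydroxy-3,7,11-trimethyl-10-methylidene-7,11-bis(triethylsilyloxy)dodeca-2,8-dienoate
Conditions: Pd(OAc)2 (10 mol %), PPh3, Et3N, LiCl, DMF, 70 °C
Reagents that add atoms: none
Why: Heck reaction: the alkenylpalladium adds to the terminal carbon of the vinyl group, and syn β-hydride elimination can only give the conjugated E diene because the neighbouring carbinol carbon has no hydrogen; the trisubstituted enoate does not insert.

**Step 10**
Reactants: 13 methyl (2E,4S,7R,8E)-4-hydroxy-3,7,11-trimethyl-10-methylidene-7,11-bis(triethylsilyloxy)dodeca-2,8-dienoate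
Product: 14 methyl (2E,4S,7R,8E)-4-acetoxy-3,7,11-trimethyl-10-methylidene-7,11-bis(triethylsilyloxy)dodeca-2,8-dienoate
Conditions: Ac2O, DMAP, pyridine, CH2Cl2, rt
Reagents that add atoms: acetic anhydride CC(=O)OC(C)=O
Why: Acylation of the secondary alcohol; it is done after step 9 because an allylic acetate would ionise with zerovalent palladium, and the acetate is later removed by the same hydride that reduces the ester.

**Step 11**
Reactants: 14 methyl (2E,4S,7R,8E)-4-acetoxy-3,7,11-trimethyl-10-methylidene-7,11-bis(triethylsilyloxy)dodeca-2,8-dienoate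
Product: 15 methyl 1β-acetoxy-4β,11-bis(triethylsilyloxy)eudesm-6-ene-9β-carboxylate (trans-fused; H5 α)
Conditions: toluene (0.01 M), BHT, 185 °C, sealed tube, base-washed glass
Reagents that add atoms: none
Why: Thermal, concerted but asynchronous [4+2] cycloaddition of the terminally activated E enoate C10=C9 to the 2-substituted diene C5=C6–C7=C8, the intramolecular Diels–Alder reaction of a 1,7,9-decatrienoate that is an established entry to trans-decalins. Ring B is the cyclohexene formed by the two new bonds C5–C10 and C8–C9, and ring A closes in the fused mode as a six-membered ring through the four-atom tether C1–C4, which folds as a chair. C5 and C10 are set by the two tether centres: the C4 silyloxy group, smaller than the C4 methyl, takes the axial site that is 1,3-syn to the incoming C10 methyl, and the C1 acetoxy group of the (4S) centre lies pseudo-equatorial and antiperiplanar to the forming C5–C10 bond, so both select the same diene face. C9 follows from suprafacial addition to the E alkene (ester cis to the C10 methyl), and the trans ring fusion from the anti arrangement of tether and diene in which the ester is endo. The step needs anti over syn closure and oxygen-axial over methyl-axial folding; the first rests on the E geometry with the endo ester, the second on the matched C1 and C4 centres, and the bulky C7 substituent holds the diene s-cis so that the trisubstituted dienophile can react at a temperature the silyl ethers survive.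

**Step 12**
Reactants: 15 methyl 1β-acetoxy-4β,11-bis(triethylsilyloxy)eudesm-6-ene-9β-carboxylate
Product: 16 methyl 1β-acetoxy-4β,11-bis(triethylsilyloxy)eudesmane-9β-carboxylate (C7 side chain β, equatorial)
Conditions: H2 (1 atm), PtO2, EtOAc, rt
Reagents that add atoms: none
Why: Heterogeneous syn-hydrogenation of C6=C7 from the α face, because the β face is covered by the axial C10 methyl and the axial C4 silyloxy group; H7 becomes α and the C11 group β.

**Step 13**
Reactants: 16 methyl 1β-acetoxy-4β,11-bis(triethylsilyloxy)eudesmane-9β-carboxylate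
Product: 17 9β-(hydroxymethyl)-4β,11-bis(triethylsilyloxy)eudesman-1β-ol
Conditions: LiAlH4, THF, 0 °C → rt; Rochelle salt
Reagents that add atoms: none
Why: Hydride reduction of the hindered methyl ester to the primary alcohol and of the acetate to the C1 carbinol in one operation; tertiary silyl ethers are inert.

**Step 14**
Reactants: 17 9β-(hydroxymethyl)-4β,11-bis(triethylsilyloxy)eudesman-1β-ol
Product: 18 1-oxo-4β,11-bis(triethylsilyloxy)eudesmane-9β-carbaldehyde
Conditions: (COCl)2, DMSO, CH2Cl2, −78 °C; Et3N, −78 → 0 °C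
Reagents that add atoms: none
Why: Swern oxidation activates both hydroxyl groups before base is added, so the 1,4-diol should give the keto aldehyde and not a lactone by way of a lactol.

**Step 15**
Reactants: 18 1-oxo-4β,11-bis(triethylsilyloxy)eudesmane-9β-carbaldehyde
Product: 19 4β,11-bis(triethylsilyloxy)eudesman-1-one
Conditions: RhCl(PPh3)3 (1.2 equiv), toluene, 110 °C
Reagents that add atoms: none
Why: Tsuji–Wilkinson decarbonylation: oxidative addition of the formyl C–H bond, CO extrusion and reductive elimination leave C9 as a methylene group; the ketone and the silyl ethers do not react.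

**Step 16**
Reactants: 19 4β,11-bis(triethylsilyloxy)eudesman-1-one
Product: 20 4β,11-bis(triethylsilyloxy)eudesm-1-en-1-yl trifluoromethanesulfonate
Conditions: KN(SiMe3)2, THF, −78 °C; PhNTf2, −78 → 0 °C
Reagents that add atoms: N-phenylbis(trifluoromethanesulfonimide) FC(F)(F)S(=O)(=O)N(c1ccccc1)S(=O)(=O)C(F)(F)F
Why: Enolate formation is possible only toward C2 because C10 is quaternary, and O-triflation gives the C1 enol triflate.

**Step 17**
Reactants: 20 4β,11-bis(triethylsilyloxy)eudesm-1-en-1-yl trifluoromethanesulfonate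
Product: 21 methyl 4β,11-bis(triethylsilyloxy)eudesm-1-ene-1-carboxylate
Conditions: Pd(OAc)2 (5 mol %), dppp, CO (1 atm), MeOH, Et3N, DMF, 60 °C
Reagents that add atoms: carbon monoxide [C-]#[O+]; methanol CO
Why: Palladium-catalysed methoxycarbonylation of an enol triflate (oxidative addition, CO insertion, methanolysis), which works for triflates next to quaternary carbons.

**Step 18**
Reactants: 21 methyl 4β,11-bis(triethylsilyloxy)eudesm-1-ene-1-carboxylate
Product: 22 methyl 4β,11-dihydroxyeudesm-1-ene-1-carboxylate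
Conditions: HF·pyridine, THF, 0 °C → rt
Reagents that add atoms: none
Why: Fluoride cleavage of both tertiary triethylsilyl ethers; the unsaturated ester is stable to buffered HF, and the free C4 hydroxyl is needed in step 19.

**Step 19**
Reactants: 22 methyl 4β,11-dihydroxyeudesm-1-ene-1-carboxylate
Product: 23 methyl 4β,11-dihydroxyeudesmane-1α-carboxylate
Conditions: [Ir(cod)(PCy3)(py)]PF6 (15 mol %), H2 (1 atm), CH2Cl2, rt
Reagents that add atoms: none
Why: Hydroxyl-directed hydrogenation: the axial homoallylic C4 hydroxyl binds the cationic iridium and H2 is delivered to the β face of C1=C2 (the arrangement known from terpinen-4-ol), so H1 becomes β and the ester carbon α, trans to the C10 methyl.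

**Step 20**
Reactants: 23 methyl 4β,11-dihydroxyeudesmane-1α-carboxylate
Product: 24 4β,11-dihydroxyeudesmane-1α-carbaldehyde
Conditions: i-Bu2AlH (3.5 equiv), CH2Cl2, −78 °C; Rochelle salt
Reagents that add atoms: none
Why: Partial reduction of the ester; the aluminium hemiacetal of the hindered ester persists at −78 °C and releases the aldehyde on neutral work-up, without epimerisation of the axial C1 centre.

**Step 21**
Reactants: 24 4β,11-dihydroxyeudesmane-1α-carbaldehyde
Product: 25 1α-(1-hydroxy-3-methylbut-2-enyl)eudesmane-4β,11-diol (both carbinol epimers)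
Conditions: Me2C=CHMgBr (5 equiv), THF, −78 → 0 °C
Reagents that add atoms: 2-methylprop-1-enylmagnesium bromide CC(C)=C[Mg]Br
Why: Grignard 1,2-addition at low temperature outruns enolisation of the aldehyde; the new carbinol centre does not matter because it is ionised in step 22.

**Step 22**
Reactants: 25 1α-(1-hydroxy-3-methylbut-2-enyl)eudesmane-4β,11-diol; 26 1,3,5-trimethoxybenzene
Product: 27 1α-[(1R)-3-methyl-1-(2,4,6-trimethoxyphenyl)but-2-enyl]eudesmane-4β,11-diol
Conditions: 26 (4 equiv), Sc(OTf)3 (5 mol %), CH2Cl2, −20 → 0 °C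
Reagents that add atoms: none
Why: Friedel–Crafts allylation (SN1): the Lewis acid ionises only the allylic alcohol to the E 1-alkyl-3,3-dimethylallyl cation, which arenes attack at the secondary terminus C1'; with C1–H eclipsing the cation plane and H1' lying under ring A, the C9 methylene blocks one face, so the arene should add from the C2 side and give the (1'R) centre.

**Step 23**
Reactants: 27 1α-[(1R)-3-methyl-1-(2,4,6-trimethoxyphenyl)but-2-enyl]eudesmane-4β,11-diol
Product: 28 1α-[(1R)-3-methyl-1-(2,4,6-trimethoxyphenyl)butyl]eudesmane-4β,11-diol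
Conditions: H2 (3 atm), 10% Pd/C, EtOAc, rt
Reagents that add atoms: none
Why: Heterogeneous hydrogenation of the trisubstituted alkene to the isobutyl group; no stereocentre is involved.

**Step 24**
Reactants: 28 1α-[(1R)-3-methyl-1-(2,4,6-trimethoxyphenyl)butyl]eudesmane-4β,11-diol
Product: 29 1α-[(1R)-1-(3,5-dibromo-2,4,6-trimethoxyphenyl)-3-methylbutyl]eudesmane-4β,11-diol
Conditions: NBS (2.1 equiv), MeCN, 0 °C, dark
Reagents that add atoms: N-bromosuccinimide BrN1C(=O)CCC1=O
Why: Electrophilic aromatic bromination of the two remaining positions of the trialkoxyarene, each activated by two ortho methoxy groups.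

**Step 25**
Reactants: 29 1α-[(1R)-1-(3,5-dibromo-2,4,6-trimethoxyphenyl)-3-methylbutyl]eudesmane-4β,11-diol
Product: 32 5-[(1R)-1-(4β,11-dihydroxyeudesman-1α-yl)-3-methylbutyl]-2,4,6-trimethoxybenzene-1,3-dicarbaldehyde, via aryldilithium dialkoxide 30 (not isolated), via bis-hemiaminolate 31 (not isolated)
Conditions: t-BuLi (6.5 equiv), THF, −78 °C; DMF, −78 → 0 °C; H2O
Reagents that add atoms: N,N-dimethylformamide CN(C)C=O
Why: After deprotonation of the two hydroxyl groups, bromine–lithium exchange at both positions gives aryllithiums flanked by methoxy groups, which are formylated by DMF; the hemiaminolates collapse to the aldehydes on aqueous work-up.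

**Step 26**
Reactants: 32 5-[(1R)-1-(4β,11-dihydroxyeudesman-1α-yl)-3-methylbutyl]-2,4,6-trimethoxybenzene-1,3-dicarbaldehyde
Product: 33 5-[(1R)-1-[(1S,4R,5S,7S,10R)-4,11-dihydroxyeudesman-1-yl]-3-methylbutyl]-2,4,6-trihydroxybenzene-1,3-dicarbaldehyde (target)
Conditions: 4-MeC6H4SLi (12 equiv), HMPA/toluene, 110 °C; aq. HCl
Reagents that add atoms: none
Why: Nucleophilic demethylation (SN2 of thiolate at the methyl carbon), possible because every methoxy group is ortho to a formyl group; the basic medium leaves the tertiary alcohols untouched.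

**Compound list**
1 | (R)-(−)-linalool | C=C[C@](C)(O)CCC=C(C)C | starting material
2 | (3R)-3,7-dimethyl-3-(triethylsilyloxy)octa-1,6-diene | C=C[C@](C)(O[Si](CC)(CC)CC)CCC=C(C)C | intermediate
3 | 3,3-dimethyl-5-[(3R)-3-methyl-3-(triethylsilyloxy)pent-4-enyl]-1,2,4-trioxolane (ozonide, not isolated) | C=C[C@](C)(O[Si](CC)(CC)CC)CCC1OOC(C)(C)O1 | intermediate
4 | (4R)-4-methyl-4-(triethylsilyloxy)hex-5-enal | C=C[C@](C)(O[Si](CC)(CC)CC)CCC=O | intermediate
5 | methyl acetoacetate | CC(=O)CC(=O)OC | starting material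
6 | methyl (2E)-3-(trifluoromethanesulfonyloxy)but-2-enoate | C/C(OS(=O)(=O)C(F)(F)F)=C\C(=O)OC | intermediate
7 | methyl (2E,4RS,7R)-4-hydroxy-3,7-dimethyl-7-(triethylsilyloxy)nona-2,8-dienoate (C4 epimers) | C=C[C@](C)(O[Si](CC)(CC)CC)CCC(O)/C(C)=C/C(=O)OC | intermediate
8 | methyl (2E,7R)-3,7-dimethyl-4-oxo-7-(triethylsilyloxy)nona-2,8-dienoate | C=C[C@](C)(O[Si](CC)(CC)CC)CCC(=O)/C(C)=C/C(=O)OC | intermediate
9 | methyl (2E,4S,7R)-4-hydroxy-3,7-dimethyl-7-(triethylsilyloxy)nona-2,8-dienoate | C=C[C@](C)(O[Si](CC)(CC)CC)CC[C@H](O)/C(C)=C/C(=O)OC | intermediate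
10 | 3-hydroxy-3-methylbutan-2-one | CC(=O)C(C)(C)O | starting material
11 | 3-methyl-3-(triethylsilyloxy)butan-2-one | CC(=O)C(C)(C)O[Si](CC)(CC)CC | intermediate
12 | 3-methyl-3-(triethylsilyloxy)but-1-en-2-yl trifluoromethanesulfonate | C=C(OS(=O)(=O)C(F)(F)F)C(C)(C)O[Si](CC)(CC)CC | intermediate
13 | methyl (2E,4S,7R,8E)-4-hydroxy-3,7,11-trimethyl-10-methylidene-7,11-bis(triethylsilyloxy)dodeca-2,8-dienoate | C=C(C(C)(C)O[Si](CC)(CC)CC)/C=C/[C@](C)(O[Si](CC)(CC)CC)CC[C@H](O)/C(C)=C/C(=O)OC | intermediate
14 | methyl (2E,4S,7R,8E)-4-acetoxy-3,7,11-trimethyl-10-methylidene-7,11-bis(triethylsilyloxy)dodeca-2,8-dienoate (key-step precursor) | C=C(C(C)(C)O[Si](CC)(CC)CC)/C=C/[C@](C)(O[Si](CC)(CC)CC)CC[C@H](OC(C)=O)/C(C)=C/C(=O)OC | intermediate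
15 | methyl 1β-acetoxy-4β,11-bis(triethylsilyloxy)eudesm-6-ene-9β-carboxylate (key-step product; trans-fused, H5 α) | CC(=O)O[C@H]1CC[C@@](C)(O[Si](CC)(CC)CC)[C@H]2C=C(C(C)(C)O[Si](CC)(CC)CC)C[C@@H](C(=O)OC)[C@]12C | intermediate
16 | methyl 1β-acetoxy-4β,11-bis(triethylsilyloxy)eudesmane-9β-carboxylate | CC(=O)O[C@H]1CC[C@@](C)(O[Si](CC)(CC)CC)[C@H]2C[C@@H](C(C)(C)O[Si](CC)(CC)CC)C[C@@H](C(=O)OC)[C@]12C | intermediate
17 | 9β-(hydroxymethyl)-4β,11-bis(triethylsilyloxy)eudesman-1β-ol | O[C@H]1CC[C@@](C)(O[Si](CC)(CC)CC)[C@H]2C[C@@H](C(C)(C)O[Si](CC)(CC)CC)C[C@@H](CO)[C@]12C | intermediate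
18 | 1-oxo-4β,11-bis(triethylsilyloxy)eudesmane-9β-carbaldehyde | O=C1CC[C@@](C)(O[Si](CC)(CC)CC)[C@H]2C[C@@H](C(C)(C)O[Si](CC)(CC)CC)C[C@@H](C=O)[C@]12C | intermediate
19 | 4β,11-bis(triethylsilyloxy)eudesman-1-one | O=C1CC[C@@](C)(O[Si](CC)(CC)CC)[C@H]2C[C@@H](C(C)(C)O[Si](CC)(CC)CC)CC[C@]12C | intermediate
20 | 4β,11-bis(triethylsilyloxy)eudesm-1-en-1-yl trifluoromethanesulfonate | FC(F)(F)S(=O)(=O)OC1=CC[C@@](C)(O[Si](CC)(CC)CC)[C@H]2C[C@@H](C(C)(C)O[Si](CC)(CC)CC)CC[C@]12C | intermediate
21 | methyl 4β,11-bis(triethylsilyloxy)eudesm-1-ene-1-carboxylate | COC(=O)C1=CC[C@@](C)(O[Si](CC)(CC)CC)[C@H]2C[C@@H](C(C)(C)O[Si](CC)(CC)CC)CC[C@]12C | intermediate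
22 | methyl 4β,11-dihydroxyeudesm-1-ene-1-carboxylate | COC(=O)C1=CC[C@@](C)(O)[C@H]2C[C@@H](C(C)(C)O)CC[C@]12C | intermediate
23 | methyl 4β,11-dihydroxyeudesmane-1α-carboxylate | COC(=O)[C@@H]1CC[C@@](C)(O)[C@H]2C[C@@H](C(C)(C)O)CC[C@]12C | intermediate
24 | 4β,11-dihydroxyeudesmane-1α-carbaldehyde | O=C[C@@H]1CC[C@@](C)(O)[C@H]2C[C@@H](C(C)(C)O)CC[C@]12C | intermediate
25 | 1α-(1-hydroxy-3-methylbut-2-enyl)eudesmane-4β,11-diol (both carbinol epimers) | CC(C)=CC(O)[C@@H]1CC[C@@](C)(O)[C@H]2C[C@@H](C(C)(C)O)CC[C@]12C | intermediate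
26 | 1,3,5-trimethoxybenzene | COc1cc(OC)cc(OC)c1 | starting material
27 | 1α-[(1R)-3-methyl-1-(2,4,6-trimethoxyphenyl)but-2-enyl]eudesmane-4β,11-diol | CC(C)=C[C@@H](c1c(OC)cc(OC)cc1OC)[C@@H]1CC[C@@](C)(O)[C@H]2C[C@@H](C(C)(C)O)CC[C@]12C | intermediate
28 | 1α-[(1R)-3-methyl-1-(2,4,6-trimethoxyphenyl)butyl]eudesmane-4β,11-diol | CC(C)C[C@@H](c1c(OC)cc(OC)cc1OC)[C@@H]1CC[C@@](C)(O)[C@H]2C[C@@H](C(C)(C)O)CC[C@]12C | intermediate
29 | 1α-[(1R)-1-(3,5-dibromo-2,4,6-trimethoxyphenyl)-3-methylbutyl]eudesmane-4β,11-diol | CC(C)C[C@@H](c1c(OC)c(Br)c(OC)c(Br)c1OC)[C@@H]1CC[C@@](C)(O)[C@H]2C[C@@H](C(C)(C)O)CC[C@]12C | intermediate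
30 | aryldilithium dialkoxide of 29 (not isolated) | CC(C)C[C@@H](c1c(OC)c([Li])c(OC)c([Li])c1OC)[C@@H]1CC[C@@](C)(O[Li])[C@H]2C[C@@H](C(C)(C)O[Li])CC[C@]12C | intermediate
31 | bis(lithium hemiaminolate) dialkoxide (not isolated) | CC(C)C[C@@H](c1c(OC)c(C(O[Li])N(C)C)c(OC)c(C(O[Li])N(C)C)c1OC)[C@@H]1CC[C@@](C)(O[Li])[C@H]2C[C@@H](C(C)(C)O[Li])CC[C@]12C | intermediate
32 | 5-[(1R)-1-(4β,11-dihydroxyeudesman-1α-yl)-3-methylbutyl]-2,4,6-trimethoxybenzene-1,3-dicarbaldehyde | CC(C)C[C@@H](c1c(OC)c(C=O)c(OC)c(C=O)c1OC)[C@@H]1CC[C@@](C)(O)[C@H]2C[C@@H](C(C)(C)O)CC[C@]12C | intermediate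
33 | 5-[(1R)-1-[(1S,4R,5S,7S,10R)-4,11-dihydroxyeudesman-1-yl]-3-methylbutyl]-2,4,6-trihydroxybenzene-1,3-dicarbaldehyde | CC(C)C[C@@H](c1c(O)c(C=O)c(O)c(C=O)c1O)[C@@H]1CC[C@@](C)(O)[C@H]2C[C@@H](C(C)(C)O)CC[C@]12C | target

**Step count**
Total: 26 steps. Longest linear sequence: 23 steps (1, 2, 4–6, 9–26).

**Steps most likely to fail**

1. Step 11 (key cycloaddition). The trisubstituted dienophile may react too slowly at a temperature at which the dienylic silyl ethers do not eliminate, or the tether may fold through the syn or the methyl-axial transition state.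

2. Step 22 (Friedel–Crafts allylation). The arene may add at the tertiary terminus of the allyl cation or from the C9 side (giving the C1' epimer), or the tertiary carbinols may ionise.
 Fallback: set out from aldehyde 24. Addition of 2,4,6-trimethoxyphenyllithium (from 26 and n-BuLi) gives 1α-[hydroxy(2,4,6-trimethoxyphenyl)methyl]eudesmane-4β,11-diol F1. Sc(OTf)3 ionises it to the aryl-stabilised cation, which 2-methylallyltrimethylsilane captures at C1' (Hosomi–Sakurai-type substitution) to give 1α-[(1R)-3-methyl-1-(2,4,6-trimethoxyphenyl)but-3-enyl]eudesmane-4β,11-diol F2. Hydrogenation then gives 28. Aryl group and isobutyl precursor change roles, so the same facial bias leads to the other C1' configuration. This is the remedy if the arene proves to enter from the C9 side, and it has no regiochemical choice.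

3. Step 19 (directed hydrogenation). Hydrogen may add from the open α face (giving the equatorial ester), or the catalyst may be deactivated before the hindered alkene reacts.
 Fallback: set out from ketone 19. Methylenation with Cp2TiMe2 gives 1-methylidene-4β,11-bis(triethylsilyloxy)eudesmane F3. mCPBA adds oxygen to the α face, away from the C10 methyl, to give the spiro-epoxide F4. MeAl(OAr)2 (Ar = 4-bromo-2,6-di-tert-butylphenyl) opens the tertiary C1–O bond with a hydride shift from the epoxide methylene anti to the leaving oxygen (Meinwald rearrangement), which places H1 β and the formyl group α in 4β,11-bis(triethylsilyloxy)eudesmane-1α-carbaldehyde F5. HF·pyridine then gives 24.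

**Further compounds**
F1 | step 22 | 1α-[hydroxy(2,4,6-trimethoxyphenyl)methyl]eudesmane-4β,11-diol | COc1cc(OC)c(C(O)[C@@H]2CC[C@@](C)(O)[C@H]3C[C@@H](C(C)(C)O)CC[C@]23C)c(OC)c1
F2 | step 22 | 1α-[(1R)-3-methyl-1-(2,4,6-trimethoxyphenyl)but-3-enyl]eudesmane-4β,11-diol | C=C(C)C[C@@H](c1c(OC)cc(OC)cc1OC)[C@@H]1CC[C@@](C)(O)[C@H]2C[C@@H](C(C)(C)O)CC[C@]12C
F3 | step 19 | 1-methylidene-4β,11-bis(triethylsilyloxy)eudesmane | C=C1CC[C@@](C)(O[Si](CC)(CC)CC)[C@H]2C[C@@H](C(C)(C)O[Si](CC)(CC)CC)CC[C@]12C
F4 | step 19 | 1,1-(epoxymethano)-4β,11-bis(triethylsilyloxy)eudesmane with the epoxide oxygen α | C1O[C@@]12CC[C@@](C)(O[Si](CC)(CC)CC)[C@H]3C[C@@H](C(C)(C)O[Si](CC)(CC)CC)CC[C@]23C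
F5 | step 19 | 4β,11-bis(triethylsilyloxy)eudesmane-1α-carbaldehyde | O=C[C@@H]1CC[C@@](C)(O[Si](CC)(CC)CC)[C@H]2C[C@@H](C(C)(C)O[Si](CC)(CC)CC)CC[C@]12C
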